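**Retrosynthetic overview**

1. Target 17 ⇒ (2S)-octabenzyl ether 16; the eight benzyl ethers are removed last by neutral hydrogenolysis.
2. 16 ⇒ aldehyde 15 by disconnecting C3–C4 of ring C of the flavanone: an enantioselective rhodium-catalysed intramolecular hydroacylation (6-endo) of a 1-arylvinyl aryl ether by the ring A aldehyde closes ring C and sets C2 on the complete biflavonoid skeleton.
3. Enabling feature: in ring C of the flavanone, C2 carries one H, the ring oxygen O1 and ring B, and lies β to the C4 ketone across the C3 methylene. Taking out that H and the C3–C4 bond leaves a ring A aldehyde (C4) and an achiral enol ether O1–C2(=C3H2)–ring B, which is one methylenation away from an aryl ester.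
4. 15 ⇒ Suzuki–Miyaura coupling C5'(ring B)–C6(luteolin) of boronate 10 with 6-iodo-tetra-O-benzylluteolin 14 (from luteolin by benzylation, C6 iodination, benzylation). The enol ether of 10 ⇒ Tebbe methylenation of aryl ester 6 (ring A phenol 2 + ring B acid 5), with the aldehyde carried as a methyl ester.
5. Ring order: both flavone rings arrive with luteolin, rings A and B of the flavanone are bought as arenes, the biaryl bond is made next, and ring C of the flavanone is formed last.

Key step: step 13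

Assumption: the biaryl axis between ring B and luteolin C6 carries no descriptor in the target and is treated as not configurationally defined; the only stereocentre is C2 (S). Compounds 1, 3 and 11 (luteolin) are taken as commercially available.

**Route**

Step 1
Reactants: 1 methyl 2,4,6-trihydroxybenzoate
Product: 2 methyl 2,4-bis(benzyloxy)-6-hydroxybenzoate
Conditions: BnBr (2.1 equiv), K2CO3, DMF, rt
Reagents that add atoms: benzyl bromide, BrCc1ccccc1
Why: Williamson etherification; the 4-OH and one ortho OH should react, while the remaining ortho OH is hydrogen-bonded to the ester carbonyl and is the least nucleophilic.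

Step 2
Reactants: 3 3-bromo-4,5-dihydroxybenzaldehyde
Product: 4 3,4-bis(benzyloxy)-5-bromobenzaldehyde
Conditions: BnBr (2.4 equiv), K2CO3, DMF, 60 °C
Reagents that add atoms: benzyl bromide, BrCc1ccccc1
Why: Williamson etherification of both catechol hydroxyls; benzyl should survive all later steps and leaves by neutral hydrogenolysis.

Step 3
Reactants: 4 3,4-bis(benzyloxy)-5-bromobenzaldehyde
Product: 5 3,4-bis(benzyloxy)-5-bromobenzoic acid
Conditions: NaClO2, NaH2PO4, 2-methyl-2-butene, t-BuOH/THF/H2O, rt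
Reagents that add atoms: sodium chlorite, [Na+].[O-]Cl=O
Why: Pinnick oxidation takes the aldehyde to the acid under buffered conditions that should leave benzyl ethers and the aryl bromide untouched.

Step 4
Reactants: 5 3,4-bis(benzyloxy)-5-bromobenzoic acid; 2 methyl 2,4-bis(benzyloxy)-6-hydroxybenzoate
Product: 6 3,5-bis(benzyloxy)-2-(methoxycarbonyl)phenyl 3,4-bis(benzyloxy)-5-bromobenzoate
Conditions: DCC, DMAP (cat.), CH2Cl2, 0 °C → rt
Reagents that add atoms: none
Why: Steglich esterification; DMAP catalysis should overcome the low nucleophilicity of the hydrogen-bonded phenol, and the new ester carbonyl carbon is the future C2 already bound to O1.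

Step 5
Reactants: 6 3,5-bis(benzyloxy)-2-(methoxycarbonyl)phenyl 3,4-bis(benzyloxy)-5-bromobenzoate
Product: 7 methyl 2,4-bis(benzyloxy)-6-({1-[3,4-bis(benzyloxy)-5-bromophenyl]ethenyl}oxy)benzoate
Conditions: Cp2Ti(μ-Cl)(μ-CH2)AlMe2 (Tebbe reagent, 1.3 equiv), pyridine (cat.), THF/toluene, −40 °C → rt; aq. NaOH work-up, basic alumina
Reagents that add atoms: Tebbe reagent, C[Al](C)C[Ti](Cl)(C1C=CC=C1)C1C=CC=C1
Why: Tebbe methylenation of an aryl benzoate to a 1-aryloxy-1-arylethene is a standard transformation; the unhindered aryl ester should react before the methyl ester, which is flanked by two ortho oxygen substituents and twisted out of conjugation.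

Step 6
Reactants: 7 methyl 2,4-bis(benzyloxy)-6-({1-[3,4-bis(benzyloxy)-5-bromophenyl]ethenyl}oxy)benzoate
Product: 8 [2,4-bis(benzyloxy)-6-({1-[3,4-bis(benzyloxy)-5-bromophenyl]ethenyl}oxy)phenyl]methanol
Conditions: i-Bu2AlH (2.5 equiv), CH2Cl2, −78 → 0 °C; basic work-up, used without storage
Reagents that add atoms: none
Why: Hydride reduction of the ester to the primary alcohol; enol ether, aryl bromide and benzyl ethers are inert to the reagent, and acid is excluded so that the benzylic OH does not add across the enol ether.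

Step 7
Reactants: 8 [2,4-bis(benzyloxy)-6-({1-[3,4-bis(benzyloxy)-5-bromophenyl]ethenyl}oxy)phenyl]methanol
Product: 9 2,4-bis(benzyloxy)-6-({1-[3,4-bis(benzyloxy)-5-bromophenyl]ethenyl}oxy)benzaldehyde
Conditions: MnO2 (excess), CH2Cl2, rt
Reagents that add atoms: none
Why: MnO2 oxidation of an electron-rich benzylic alcohol to the aldehyde under neutral conditions that should not hydrolyse the acid-labile enol ether.

Step 8
Reactants: 9 2,4-bis(benzyloxy)-6-({1-[3,4-bis(benzyloxy)-5-bromophenyl]ethenyl}oxy)benzaldehyde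
Product: 10 2,4-bis(benzyloxy)-6-({1-[3,4-bis(benzyloxy)-5-(4,4,5,5-tetramethyl-1,3,2-dioxaborolan-2-yl)phenyl]ethenyl}oxy)benzaldehyde
Conditions: bis(pinacolato)diboron, Pd(dppf)Cl2 (5 mol %), KOAc, 1,4-dioxane, 80 °C
Reagents that add atoms: bis(pinacolato)diboron, CC1(C)OB(OC1(C)C)B1OC(C)(C)C(C)(C)O1
Why: Miyaura borylation of the aryl bromide; the weak base KOAc should leave aldehyde and enol ether untouched, and boron is placed on the less hindered coupling partner.

Step 9
Reactants: 11 luteolin (2-(3,4-dihydroxyphenyl)-5,7-dihydroxy-4H-chromen-4-one)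
Product: 12 7-(benzyloxy)-2-[3,4-bis(benzyloxy)phenyl]-5-hydroxy-4H-chromen-4-one
Conditions: BnBr (3.3 equiv), K2CO3, DMF, rt
Reagents that add atoms: benzyl bromide, BrCc1ccccc1
Why: Williamson etherification; the 5-OH, chelated to the C4 carbonyl, is the least reactive and should stay free with three equivalents of BnBr.

Step 10
Reactants: 12 7-(benzyloxy)-2-[3,4-bis(benzyloxy)phenyl]-5-hydroxy-4H-chromen-4-one
Product: 13 7-(benzyloxy)-2-[3,4-bis(benzyloxy)phenyl]-5-hydroxy-6-iodo-4H-chromen-4-one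
Conditions: BnMe3N·ICl2 (1.1 equiv), CaCO3, CH2Cl2/MeOH, rt
Reagents that add atoms: benzyltrimethylammonium dichloroiodate, C[N+](C)(C)Cc1ccccc1.Cl[I-]Cl
Why: Electrophilic aromatic iodination; with a free 5-hydroxyl and a 7-alkoxy group this reagent is known to iodinate 5,7-dioxygenated flavones ortho to the phenol at C6 and not at C8.

Step 11
Reactants: 13 7-(benzyloxy)-2-[3,4-bis(benzyloxy)phenyl]-5-hydroxy-6-iodo-4H-chromen-4-one
Product: 14 5,7-bis(benzyloxy)-2-[3,4-bis(benzyloxy)phenyl]-6-iodo-4H-chromen-4-one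
Conditions: BnBr, K2CO3, DMF, 60 °C
Reagents that add atoms: benzyl bromide, BrCc1ccccc1
Why: Williamson etherification of the chelated 5-OH at higher temperature removes the acidic phenol before the coupling and gives a uniformly benzyl-protected partner.

Step 12
Reactants: 10 2,4-bis(benzyloxy)-6-({1-[3,4-bis(benzyloxy)-5-(4,4,5,5-tetramethyl-1,3,2-dioxaborolan-2-yl)phenyl]ethenyl}oxy)benzaldehyde; 14 5,7-bis(benzyloxy)-2-[3,4-bis(benzyloxy)phenyl]-6-iodo-4H-chromen-4-one
Product: 15 2,4-bis(benzyloxy)-6-[(1-{3,4-bis(benzyloxy)-5-[5,7-bis(benzyloxy)-2-(3,4-bis(benzyloxy)phenyl)-4-oxo-4H-chromen-6-yl]phenyl}ethenyl)oxy]benzaldehyde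
Conditions: Pd(OAc)2 (5 mol %), SPhos (10 mol %), K3PO4, toluene/H2O, 80 °C
Reagents that add atoms: none
Why: Suzuki–Miyaura coupling placed before ring closure so that C2 never meets base; the electron-rich biaryl phosphine should allow oxidative addition into the doubly ortho-substituted iodide, and aldehyde, enol ether and flavone tolerate phosphate.

Step 13
Reactants: 15 2,4-bis(benzyloxy)-6-[(1-{3,4-bis(benzyloxy)-5-[5,7-bis(benzyloxy)-2-(3,4-bis(benzyloxy)phenyl)-4-oxo-4H-chromen-6-yl]phenyl}ethenyl)oxy]benzaldehyde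
Product: 16 (2S)-5,7-bis(benzyloxy)-2-{3,4-bis(benzyloxy)-5-[5,7-bis(benzyloxy)-2-(3,4-bis(benzyloxy)phenyl)-4-oxo-4H-chromen-6-yl]phenyl}-2,3-dihydro-4H-chromen-4-one
Conditions: [Rh(cod)Cl]2 (5 mol %), DTBM-SEGPHOS (10 mol %, enantiomer giving the required C2 configuration), NaB[3,5-(CF3)2C6H3]4 (10 mol %), degassed 1,4-dioxane, 80 °C
Reagents that add atoms: none
Why: Proposed new method: oxidative addition of the aldehyde C–H bond to the cationic monovalent rhodium bisphosphine gives an acyl rhodium hydride that binds the 1,1-disubstituted enol ether; migratory insertion puts the hydride on the aryl- and oxygen-bearing carbon (future C2) and rhodium on the terminal CH2, and C–C reductive elimination forms the C3–C4 bond in an isomerization with no by-product. The closest known reaction type is the rhodium-catalysed enantioselective intramolecular hydroacylation of 1,1-disubstituted alkenes in ortho-allylbenzaldehydes (six-membered aryl ketones) and in 4-substituted pent-4-enals; new here is that the alkene is an aryl enol ether, with oxygen as the tether atom. Ring C closes in the 6-endo-trig sense, the acyl carbon bonding to the terminal alkene carbon. The C2 centre is set in the hydride insertion, whose enantioface is chosen by the chiral bisphosphine (catalyst control); the sense of induction is to be checked on a model 2-[(1-arylvinyl)oxy]benzaldehyde and the ligand enantiomer fixed as the model demands. The step needs endo over exo regioselectivity and reductive elimination over decarbonylation: the exo path would have to eliminate from a tertiary alkyl rhodium centre to a quaternary benzofuranone, which the α-aryl, α-aryloxy substitution of the alkene blocks, while insertion is reversible, and the bound alkene plus the two ortho oxygens should hold the acyl hydride against CO loss. The flavone enone, aryl ethers and benzyl ethers should be inert to the catalyst.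

Step 14
Reactants: 16 (2S)-5,7-bis(benzyloxy)-2-{3,4-bis(benzyloxy)-5-[5,7-bis(benzyloxy)-2-(3,4-bis(benzyloxy)phenyl)-4-oxo-4H-chromen-6-yl]phenyl}-2,3-dihydro-4H-chromen-4-one
Product: 17 (2S)-2-{5-[2-(3,4-dihydroxyphenyl)-5,7-dihydroxy-4-oxo-4H-chromen-6-yl]-3,4-dihydroxyphenyl}-5,7-dihydroxy-2,3-dihydro-4H-chromen-4-one (target)
Conditions: H2 (1 atm), Pd/C (10 wt % Pd), THF/MeOH, rt; stopped after uptake of eight equivalents
Reagents that add atoms: none
Why: Hydrogenolysis of the eight benzyl ethers under neutral conditions avoids the base-induced ring opening to the chalcone that would racemize C2 of a 5-hydroxyflavanone, and mild pressure should spare the flavone C2–C3 double bond and the C2–O1 bond.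

**Compound list**

1 | methyl 2,4,6-trihydroxybenzoate | COC(=O)c1c(O)cc(O)cc1O | starting material
2 | methyl 2,4-bis(benzyloxy)-6-hydroxybenzoate | COC(=O)c1c(O)cc(OCc2ccccc2)cc1OCc1ccccc1 | intermediate
3 | 3-bromo-4,5-dihydroxybenzaldehyde | O=Cc1cc(O)c(O)c(Br)c1 | starting material
4 | 3,4-bis(benzyloxy)-5-bromobenzaldehyde | O=Cc1cc(Br)c(OCc2ccccc2)c(OCc2ccccc2)c1 | intermediate
5 | 3,4-bis(benzyloxy)-5-bromobenzoic acid | OC(=O)c1cc(Br)c(OCc2ccccc2)c(OCc2ccccc2)c1 | intermediate
6 | 3,5-bis(benzyloxy)-2-(methoxycarbonyl)phenyl 3,4-bis(benzyloxy)-5-bromobenzoate | COC(=O)c1c(OC(=O)c2cc(Br)c(OCc3ccccc3)c(OCc3ccccc3)c2)cc(OCc2ccccc2)cc1OCc1ccccc1 | intermediate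
7 | methyl 2,4-bis(benzyloxy)-6-({1-[3,4-bis(benzyloxy)-5-bromophenyl]ethenyl}oxy)benzoate | COC(=O)c1c(OC(=C)c2cc(Br)c(OCc3ccccc3)c(OCc3ccccc3)c2)cc(OCc2ccccc2)cc1OCc1ccccc1 | intermediate
8 | [2,4-bis(benzyloxy)-6-({1-[3,4-bis(benzyloxy)-5-bromophenyl]ethenyl}oxy)phenyl]methanol | OCc1c(OC(=C)c2cc(Br)c(OCc3ccccc3)c(OCc3ccccc3)c2)cc(OCc2ccccc2)cc1OCc1ccccc1 | intermediate
9 | 2,4-bis(benzyloxy)-6-({1-[3,4-bis(benzyloxy)-5-bromophenyl]ethenyl}oxy)benzaldehyde | O=Cc1c(OC(=C)c2cc(Br)c(OCc3ccccc3)c(OCc3ccccc3)c2)cc(OCc2ccccc2)cc1OCc1ccccc1 | intermediate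
10 | 2,4-bis(benzyloxy)-6-({1-[3,4-bis(benzyloxy)-5-(4,4,5,5-tetramethyl-1,3,2-dioxaborolan-2-yl)phenyl]ethenyl}oxy)benzaldehyde | O=Cc1c(OC(=C)c2cc(B3OC(C)(C)C(C)(C)O3)c(OCc3ccccc3)c(OCc3ccccc3)c2)cc(OCc2ccccc2)cc1OCc1ccccc1 | intermediate
11 | luteolin, 2-(3,4-dihydroxyphenyl)-5,7-dihydroxy-4H-chromen-4-one | O=c1cc(-c2ccc(O)c(O)c2)oc2cc(O)cc(O)c12 | starting material
12 | 7-(benzyloxy)-2-[3,4-bis(benzyloxy)phenyl]-5-hydroxy-4H-chromen-4-one | O=c1cc(-c2ccc(OCc3ccccc3)c(OCc3ccccc3)c2)oc2cc(OCc3ccccc3)cc(O)c12 | intermediate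
13 | 7-(benzyloxy)-2-[3,4-bis(benzyloxy)phenyl]-5-hydroxy-6-iodo-4H-chromen-4-one | O=c1cc(-c2ccc(OCc3ccccc3)c(OCc3ccccc3)c2)oc2cc(OCc3ccccc3)c(I)c(O)c12 | intermediate
14 | 5,7-bis(benzyloxy)-2-[3,4-bis(benzyloxy)phenyl]-6-iodo-4H-chromen-4-one | O=c1cc(-c2ccc(OCc3ccccc3)c(OCc3ccccc3)c2)oc2cc(OCc3ccccc3)c(I)c(OCc3ccccc3)c12 | intermediate
15 | 2,4-bis(benzyloxy)-6-[(1-{3,4-bis(benzyloxy)-5-[5,7-bis(benzyloxy)-2-(3,4-bis(benzyloxy)phenyl)-4-oxo-4H-chromen-6-yl]phenyl}ethenyl)oxy]benzaldehyde | O=Cc1c(OC(=C)c2cc(-c3c(OCc4ccccc4)cc4oc(-c5ccc(OCc6ccccc6)c(OCc6ccccc6)c5)cc(=O)c4c3OCc3ccccc3)c(OCc3ccccc3)c(OCc3ccccc3)c2)cc(OCc2ccccc2)cc1OCc1ccccc1 | intermediate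
16 | (2S)-5,7-bis(benzyloxy)-2-{3,4-bis(benzyloxy)-5-[5,7-bis(benzyloxy)-2-(3,4-bis(benzyloxy)phenyl)-4-oxo-4H-chromen-6-yl]phenyl}-2,3-dihydro-4H-chromen-4-one | O=C1C[C@@H](c2cc(OCc3ccccc3)c(OCc3ccccc3)c(-c3c(OCc4ccccc4)cc4oc(-c5ccc(OCc6ccccc6)c(OCc6ccccc6)c5)cc(=O)c4c3OCc3ccccc3)c2)Oc2cc(OCc3ccccc3)cc(OCc3ccccc3)c21 | intermediate
17 | (2S)-2-{5-[2-(3,4-dihydroxyphenyl)-5,7-dihydroxy-4-oxo-4H-chromen-6-yl]-3,4-dihydroxyphenyl}-5,7-dihydroxy-2,3-dihydro-4H-chromen-4-one | O=C1C[C@@H](c2cc(O)c(O)c(-c3c(O)cc4oc(-c5ccc(O)c(O)c5)cc(=O)c4c3O)c2)Oc2cc(O)cc(O)c21 | target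

**Step count**

Total step count: 14.
Longest linear sequence: 10 steps (steps 2, 3, 4, 5, 6, 7, 8, 12, 13, 14, from 3 to 17).

**Steps most likely to fail**

Step 13 (Proposed new method). The acyl rhodium hydride may lose CO before insertion, the many Lewis-basic oxygens may inhibit the catalyst, insertion may be slow at the hindered enol ether, or enantioface discrimination may be weak. The fallback is the classical chalcone route with separation of enantiomers and sets out from 4. Claisen–Schmidt condensation of 4 with commercially available 1-[2,4-bis(benzyloxy)-6-hydroxyphenyl]ethanone (CC(=O)c1c(O)cc(OCc2ccccc2)cc1OCc1ccccc1; KOH, EtOH, rt) should give the chalcone (E)-1-[2,4-bis(benzyloxy)-6-hydroxyphenyl]-3-[3,4-bis(benzyloxy)-5-bromophenyl]prop-2-en-1-one F1. NaOAc in refluxing EtOH should close it by intramolecular oxa-Michael addition to racemic 5,7-bis(benzyloxy)-2-[3,4-bis(benzyloxy)-5-bromophenyl]-2,3-dihydro-4H-chromen-4-one F2. Miyaura borylation under the conditions of step 8 should give the racemic pinacol boronate F3, and Suzuki–Miyaura coupling with 14 under the conditions of step 12 should give the racemic octabenzyl ether F4; base-induced ring opening is harmless at this stage because the material is racemic. Preparative HPLC on a chiral stationary phase would separate F4 into the (2R)-enantiomer F5, which can be re-equilibrated with NaOAc, and the (2S)-enantiomer, which comes back to the route at 16.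

Step 12. Oxidative addition into the doubly ortho-substituted iodide may be slow, so that protodeboronation of 10 or base-mediated decomposition wins. The fallback is a base-free Stille coupling and sets out from 9. Stannylation with hexamethylditin (Pd(PPh3)4, toluene, 100 °C) should give 2,4-bis(benzyloxy)-6-({1-[3,4-bis(benzyloxy)-5-(trimethylstannyl)phenyl]ethenyl}oxy)benzaldehyde F6. Copper-assisted Stille coupling of F6 with 14 (Pd(PPh3)4, CuI, CsF, DMF, 45 °C) comes back to the route at 15.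

Step 14. Hydrogenation may run on into the flavone C2–C3 double bond or cleave the benzylic C2–O1 bond of the flavanone, or stall at the hindered benzyl ethers next to the biaryl axis. The fallback replaces reductive cleavage by Lewis-acid dealkylation with a cation scavenger: 16 is treated with BCl3 and pentamethylbenzene in CH2Cl2 at −78 °C and quenched with MeOH at low temperature, which goes directly from 16 to 17 without new intermediates.

**Further compounds**

F1 | step 13 | (E)-1-[2,4-bis(benzyloxy)-6-hydroxyphenyl]-3-[3,4-bis(benzyloxy)-5-bromophenyl]prop-2-en-1-one | O=C(/C=C/c1cc(Br)c(OCc2ccccc2)c(OCc2ccccc2)c1)c1c(O)cc(OCc2ccccc2)cc1OCc1ccccc1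
F2 | step 13 | racemic 5,7-bis(benzyloxy)-2-[3,4-bis(benzyloxy)-5-bromophenyl]-2,3-dihydro-4H-chromen-4-one | O=C1CC(c2cc(Br)c(OCc3ccccc3)c(OCc3ccccc3)c2)Oc2cc(OCc3ccccc3)cc(OCc3ccccc3)c21
F3 | step 13 | racemic 5,7-bis(benzyloxy)-2-[3,4-bis(benzyloxy)-5-(4,4,5,5-tetramethyl-1,3,2-dioxaborolan-2-yl)phenyl]-2,3-dihydro-4H-chromen-4-one | O=C1CC(c2cc(B3OC(C)(C)C(C)(C)O3)c(OCc3ccccc3)c(OCc3ccccc3)c2)Oc2cc(OCc3ccccc3)cc(OCc3ccccc3)c21
F4 | step 13 | racemic 5,7-bis(benzyloxy)-2-{3,4-bis(benzyloxy)-5-[5,7-bis(benzyloxy)-2-(3,4-bis(benzyloxy)phenyl)-4-oxo-4H-chromen-6-yl]phenyl}-2,3-dihydro-4H-chromen-4-one | O=C1CC(c2cc(OCc3ccccc3)c(OCc3ccccc3)c(-c3c(OCc4ccccc4)cc4oc(-c5ccc(OCc6ccccc6)c(OCc6ccccc6)c5)cc(=O)c4c3OCc3ccccc3)c2)Oc2cc(OCc3ccccc3)cc(OCc3ccccc3)c21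
F5 | step 13 | (2R)-5,7-bis(benzyloxy)-2-{3,4-bis(benzyloxy)-5-[5,7-bis(benzyloxy)-2-(3,4-bis(benzyloxy)phenyl)-4-oxo-4H-chromen-6-yl]phenyl}-2,3-dihydro-4H-chromen-4-one | O=C1C[C@H](c2cc(OCc3ccccc3)c(OCc3ccccc3)c(-c3c(OCc4ccccc4)cc4oc(-c5ccc(OCc6ccccc6)c(OCc6ccccc6)c5)cc(=O)c4c3OCc3ccccc3)c2)Oc2cc(OCc3ccccc3)cc(OCc3ccccc3)c21
F6 | step 12 | 2,4-bis(benzyloxy)-6-({1-[3,4-bis(benzyloxy)-5-(trimethylstannyl)phenyl]ethenyl}oxy)benzaldehyde | O=Cc1c(OC(=C)c2cc([Sn](C)(C)C)c(OCc3ccccc3)c(OCc3ccccc3)c2)cc(OCc2ccccc2)cc1OCc1ccccc1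
F0 | step 14 | none | none
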